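## Structural features

The target is a symmetric dimer: two identical bibenzyl halves joined by one CH2 group between the C1 carbons of the two rings B. Each ring B is a tetrasubstituted benzene with the bridge at C1, a methyl ether at C2, a free hydroxyl at C4 and the CH2CH2 tether to ring A at C6. Ring A is a 4-hydroxy-3-methoxyphenyl group. The molecule has no stereocentre, so no stereocentres are adjacent. The only stereocentres on the route are transient ones at C1 and C6 of the ring B precursors, and they are erased on the way. The fragile parts are the four free phenols, above all the electron-rich resorcinol-type rings B (easily oxidized and easily substituted by electrophiles), and the doubly benzylic bridge. The real difficulty is twofold. The bridge must sit on a carbon flanked by two ortho substituents (C2–OMe and C6–tether) in both rings, a position that arylation chemistry does not favour. And the C2 oxygen (methylated) must be told apart from the C4 oxygen (free) and from the ring A phenol. The key step uses the fact that the bridge CH2 plus C1 and C2 of both rings B form the carbon skeleton of a propane-1,1,3,3-tetracarboxylate (malonate carbon = C1, one ester carbon = C2, its carbonyl oxygen = the C2 oxygen). C3 to C6 with the tether are the four-carbon unit of a methyl enone. The bridge is therefore carried in ready-made and its position is fixed by connectivity.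

## Logic of the disconnections

15 to 14: the two O–benzyl bonds on rings A are cut last. The ring A phenols must stay masked through base, oxidant, silylation and methylation, and benzyl leaves under neutral hydrogen. The gain is a final step that touches only protecting groups. The demand is that hydrogenolysis spares the diarylmethane C–C bonds and the aryl methyl ethers.

14 to 13 to 12 to 11: the C2–O–CH3 bonds are cut, with a silyl group placed on the C4 oxygens beforehand and removed afterwards. The C2 and C4 hydroxyls of 11 differ only in their surroundings (C2–OH lies next to the bridge, C4–OH between two ring hydrogens). The gain is that 11 has four equivalent-by-symmetry pairs of oxygens and no methyl ether on ring B. The demand is that silylation picks the C4 hydroxyl in both rings, and that methylation reaches the hindered C2 hydroxyl without loss of the silyl ether.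

11 to 10: both rings B are taken back to cyclohexane-1,3-diones (two hydrogens added per ring). The 1,3-dioxygen pattern with adjacent carbon substituents at C1 and C6 is that of a Michael–Claisen adduct. The gain is that arene synthesis becomes carbonyl chemistry. The demand is a twofold dehydrogenation that leaves benzyl ethers and the electron-rich product intact.

10 to 8 (through 9): a methoxycarbonyl group is put back on C1 of each ring. The ester is what makes C1 a malonate-type nucleophile and what supplies C2. The demand is hydrolysis of a hindered ester on a quaternary carbon followed by decarboxylation.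

8 to 5 and 6 (through 7): in each ring the C1–C6 and C2–C3 bonds are cut, four bonds in all. This opens both rings B at once and returns two equivalents of 5 and one of 6, which already holds the bridge. The demand is conjugate addition of a hindered, doubly stabilized carbanion twice, and ring closure before the adducts revert.

5 to 3 and 4: the C3=C4 double bond of 5 is cut. The stabilized ylide 4 gives the (E)-olefin reliably, and 3 is a simple aldehyde.

3 to 2 to 1: oxidation level adjustment (aldehyde from primary alcohol) and the O–benzyl bond. 1 already has the ring A substitution pattern and the three-carbon chain, so no C–C bond has to be made on this side.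

## Other disconnections considered

Alternative 1: The cut is at the two C4–O bonds of rings B, traced back to C–H bonds in bis{2-methoxy-6-[2-(3-methoxy-4-triisopropylsilyloxyphenyl)ethyl]phenyl}methane A1. In the forward step A1 would be borylated at C4 of both rings B with [Ir(OMe)(cod)]2, a bipyridine ligand and a diboron reagent, and the boronates oxidized with peroxide in the same flask to the bis-phenol A2. Desilylation of A2 would then give 15.
- In favour: iridium-catalysed borylation is sterically governed, and in ring B only C4–H has no ortho substituent. The oxygen is placed without any differentiation of hydroxyls, the methyl ethers are present from the start, and only one kind of protecting group is needed.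
- Against: A1 must first be built, and that means making the doubly ortho-substituted diarylmethane by arylation or cross-coupling, the very problem the chosen plan avoids. The C5 and C6 hydrogens of ring A and the benzylic positions could compete, and two borylations per molecule must both go to completion.
- Comparison: on step economy after the key step this alternative is better (two operations against six), and on protecting-group economy it is the equal or the better. On structure the chosen plan is stronger, because the bridge position follows from connectivity and not from a coupling. On mechanism the chosen plan uses only carbonyl chemistry from cheap materials, while the alternative depends on catalyst-controlled site selection in a large substrate. The overall step count would probably be similar once the route to A1 is counted.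

Alternative 2: The cuts are, in each ring B, the C1–bridge bond and the C6–Cα bond of the tether. In the forward step the aryne released by CsF from 5-(benzyloxy)-3-methoxy-2-(trimethylsilyl)phenyl trifluoromethanesulfonate A3 would insert twice into the two C(O)–CH2 bonds of dimethyl 3-oxopentanedioate A4 (aryne acyl-alkylation) to give the benzophenone A5.
- In favour: four C–C bonds form in one flask. The regiochemistry follows from the polarization of a 3-methoxyaryne: the enolate carbon adds remote from OMe and the aryl anion next to OMe attacks the ketone. The oxygen pattern is built into A3 (OMe at C2, OBn at C4), so no late distinction of the ring B oxygens is needed and one hydrogenolysis frees all phenols. On this point the alternative is better than the chosen plan.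
- Against: the second insertion has to pass through an aryl ketone that is already ortho-disubstituted and would give a tetra-ortho-substituted benzophenone, so it is the weak link. No ring is formed, so the arene must be made beforehand, and A3 needs several steps. Afterwards the hindered diaryl ketone must be reduced to CH2 and each CH2CO2Me arm turned into the CH2CH2–ring A tether (a C–C bond to ring A and a deoxygenation, twice).
- Comparison: the two plans are equal in the number of skeletal bonds made in the key step. The alternative is better on oxygen differentiation. The chosen plan is better on what follows, because the bridge is already at the CH2 level and the tethers are complete, and on the accessibility of the precursors.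

Alternative 3: The cuts are, in each ring B, C1–C2, C3–C4 and C4–C5. In the forward step the methylene-bridged bis(cyclobutenone) A6 would be heated with methoxyacetylene A7. Each cyclobutenone opens to a vinylketene, adds A7 in a [2+2] step, reopens to a dienylketene and closes by 6π electrocyclization. Tautomerization then gives the bis-phenol A8, which is the same compound as 14.
- In favour: the C4 hydroxyl comes from the ketene carbonyl and the C2 methyl ether from the alkyne, so the oxygens are differentiated by mechanism. The rings are aromatic at once without an oxidant, and A8 is one hydrogenolysis away from 15. After the key step this is clearly better than the chosen plan (one step against six), and six skeletal bonds are formed against four.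
- Against: A6 is hard to reach. Two 2,3-disubstituted cyclobutenones joined through C2 would have to come from a ketene–alkyne cycloaddition on an unsymmetrical, base-sensitive skipped diyne, where the regiochemistry on each alkyne is poorly controlled. A7 is volatile and hazardous and would be used in excess in a sealed vessel, and a twofold pericyclic cascade must run cleanly in one molecule.
- Comparison: both plans close the two rings B in one operation and are equal there. The alternative is better in end-game length and redox economy. The chosen plan is better in precursor access (three steps from a commercial alcohol plus a commercial linchpin) and in the reliability of each single step. The risk of the alternative sits in making A6, that of the chosen plan in the congested double annulation.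

Key step: step 4

Assumption: compounds 1, 4 and 6 are taken as purchasable.

Remark: each Claisen closure in step 4 is classed as 6-(enolendo)-exo-trig, because the enolate double bond (C3=C4) lies inside the ring that forms.

## Route

Step 1
Reactants: 1 3-(4-hydroxy-3-methoxyphenyl)propan-1-ol
Product: 2 3-(4-benzyloxy-3-methoxyphenyl)propan-1-ol
Conditions: BnBr (1.1 equiv), K2CO3, acetone, reflux
Reagents that add atoms: benzyl bromide, BrCc1ccccc1
Why: Williamson ether synthesis; K2CO3 deprotonates only the phenol (the primary alcohol is far less acidic), so benzylation is chemoselective for the ring A oxygen.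

Step 2
Reactants: 2 3-(4-benzyloxy-3-methoxyphenyl)propan-1-ol
Product: 3 3-(4-benzyloxy-3-methoxyphenyl)propanal
Conditions: Dess–Martin periodinane (1.2 equiv), CH2Cl2, 0 °C to rt
Reagents that add atoms: none
Why: Dess–Martin oxidation of a primary alcohol stops at the aldehyde under neutral anhydrous conditions and leaves the benzyl ether and the electron-rich arene alone.

Step 3
Reactants: 3 3-(4-benzyloxy-3-methoxyphenyl)propanal; 4 1-(triphenylphosphoranylidene)propan-2-one
Product: 5 (E)-6-(4-benzyloxy-3-methoxyphenyl)hex-3-en-2-one
Conditions: CH2Cl2, 40 °C
Reagents that add atoms: none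
Why: Wittig olefination with a ketone-stabilized ylide; reversible oxaphosphetane formation leads to the (E)-enone, and the aldehyde is the only electrophilic site.

Step 4
Reactants: 5 (E)-6-(4-benzyloxy-3-methoxyphenyl)hex-3-en-2-one (2.1 equiv); 6 tetramethyl propane-1,1,3,3-tetracarboxylate
Product: 8 dimethyl 1,1'-methylenebis{6-[2-(4-benzyloxy-3-methoxyphenyl)ethyl]-2,4-dioxocyclohexane-1-carboxylate} (diastereomer mixture), via bis-Michael adduct 7 (not isolated)
Conditions: NaOMe (2.5 equiv), MeOH, rt, then 65 °C; then cold 1 M HCl
Reagents that add atoms: none
Why: Twofold Michael–Claisen annulation, the reaction type of the classical malonate/enone route to cyclohexane-1,3-diones (dimedone and 5-alkylresorcinol syntheses), here with a 2-substituted malonate on each side. NaOMe deprotonates each malonate carbon of 6, which adds 1,4 to C4 of 5 (ring C6) to give 7; the methyl ketone enolate carbon (ring C3) then attacks one of the two geminal esters (ring C2) and methoxide leaves. Each ring B closes in the 6-(enolendo)-exo-trig mode, since both carbons of the attacking enolate end up inside the new ring; the enolate at the internal CH2 could only give a four-membered ring and should not compete. The Claisen products have no acidic hydrogen at C1 but are trapped as the C3 enolates of the 1,3-diones, which makes both closures irreversible and shields C2 from retro-Claisen attack. Stereocentres arise at C1 and C6 of each ring without control (C6 in the reversible conjugate addition, C1 by the choice between diastereotopic esters); none survives steps 5 and 6, so a diastereomer mixture is acceptable. The step needs 1,4- over 1,2-addition, which the soft, hindered, doubly stabilized malonate anion secures under equilibrating conditions in which any aldol-type adduct reverts. It also needs the linchpin to stay intact: loss of a malonate anion from the anion of 6 is reversible and uphill, and it is kept down by running the conjugate additions at room temperature before heating for the Claisen closures. The bridge CH2 comes in with 6, so its place between C2 and C6 of both rings is fixed by connectivity.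

Step 5
Reactants: 8 dimethyl 1,1'-methylenebis{6-[2-(4-benzyloxy-3-methoxyphenyl)ethyl]-2,4-dioxocyclohexane-1-carboxylate}
Product: 10 4,4'-methylenebis{5-[2-(4-benzyloxy-3-methoxyphenyl)ethyl]cyclohexane-1,3-dione} (diastereomer mixture), via bis-keto-acid 9 (not isolated)
Conditions: 2 M NaOH, MeOH/H2O, reflux; then HCl to pH 1, 70 °C
Reagents that add atoms: none
Why: Ester saponification then decarboxylation of the β-keto acids; in base the diones are enolates, which protects C2 from retro-Claisen cleavage, and after acidification each C1 acid loses CO2 through the C2 ketone. The C1 ester stereocentres vanish and the remaining C1/C6 cis/trans mixture is of no consequence.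

Step 6
Reactants: 10 4,4'-methylenebis{5-[2-(4-benzyloxy-3-methoxyphenyl)ethyl]cyclohexane-1,3-dione}
Product: 11 4,4'-methylenebis{5-[2-(4-benzyloxy-3-methoxyphenyl)ethyl]benzene-1,3-diol}
Conditions: I2 (0.4 equiv), DMSO, 80 °C; aq. Na2S2O3 work-up
Reagents that add atoms: none
Why: Iodine-catalysed dehydrogenative aromatization of cyclohexane-1,3-diones (enol iodination at C5, loss of HI, tautomerization), with DMSO reoxidizing HI to I2; benzyl and methyl aryl ethers are inert, and the last sp3 stereocentres at C1 and C6 are removed.

Step 7
Reactants: 11 4,4'-methylenebis{5-[2-(4-benzyloxy-3-methoxyphenyl)ethyl]benzene-1,3-diol}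
Product: 12 2,2'-methylenebis{3-[2-(4-benzyloxy-3-methoxyphenyl)ethyl]-5-(triisopropylsilyloxy)phenol}
Conditions: TIPSCl (2.1 equiv), imidazole, DMF, 0 °C to rt
Reagents that add atoms: chlorotri(propan-2-yl)silane (TIPSCl), CC(C)[Si](Cl)(C(C)C)C(C)C
Why: Silylation of phenols with a bulky silyl chloride under imidazole catalysis is governed by access to oxygen; the C4 hydroxyls lie between two ring hydrogens while the C2 hydroxyls are flanked by the diarylmethane bridge, so two equivalents should go to C4 and C4'.

Step 8
Reactants: 12 2,2'-methylenebis{3-[2-(4-benzyloxy-3-methoxyphenyl)ethyl]-5-(triisopropylsilyloxy)phenol}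
Product: 13 bis{2-[2-(4-benzyloxy-3-methoxyphenyl)ethyl]-6-methoxy-4-(triisopropylsilyloxy)phenyl}methane
Conditions: MeI (excess), K2CO3, acetone, 50 °C
Reagents that add atoms: iodomethane, CI
Why: Williamson O-methylation of the remaining C2 phenols with a small electrophile; the aryl triisopropylsilyl ethers tolerate K2CO3 in acetone and cannot migrate to the meta-disposed C2 oxygen.

Step 9
Reactants: 13 bis{2-[2-(4-benzyloxy-3-methoxyphenyl)ethyl]-6-methoxy-4-(triisopropylsilyloxy)phenyl}methane
Product: 14 bis{2-[2-(4-benzyloxy-3-methoxyphenyl)ethyl]-4-hydroxy-6-methoxyphenyl}methane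
Conditions: TBAF (2.2 equiv), AcOH (2.2 equiv), THF, 0 °C to rt
Reagents that add atoms: none
Why: Fluoride-mediated cleavage of aryl silyl ethers, driven by Si–F bond formation; acetic acid buffers the phenoxides, and benzyl and methyl ethers are untouched.

Step 10
Reactants: 14 bis{2-[2-(4-benzyloxy-3-methoxyphenyl)ethyl]-4-hydroxy-6-methoxyphenyl}methane
Product: 15 bis{4-hydroxy-2-[2-(4-hydroxy-3-methoxyphenyl)ethyl]-6-methoxyphenyl}methane
Conditions: H2 (1 atm), Pd/C (10% Pd on carbon), EtOAc/MeOH, rt
Reagents that add atoms: none
Why: Catalytic hydrogenolysis of the two benzyl aryl ethers; aryl methyl ethers, free phenols and the diarylmethane C–C bonds are stable at room temperature and one atmosphere.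

## Compound list

1 | 3-(4-hydroxy-3-methoxyphenyl)propan-1-ol (dihydroconiferyl alcohol) | COc1cc(CCCO)ccc1O | starting material
2 | 3-(4-benzyloxy-3-methoxyphenyl)propan-1-ol | COc1cc(CCCO)ccc1OCc1ccccc1 | intermediate
3 | 3-(4-benzyloxy-3-methoxyphenyl)propanal | COc1cc(CCC=O)ccc1OCc1ccccc1 | intermediate
4 | 1-(triphenylphosphoranylidene)propan-2-one | CC(=O)C=P(c1ccccc1)(c1ccccc1)c1ccccc1 | starting material
5 | (E)-6-(4-benzyloxy-3-methoxyphenyl)hex-3-en-2-one | CC(=O)/C=C/CCc1ccc(OCc2ccccc2)c(OC)c1 | intermediate
6 | tetramethyl propane-1,1,3,3-tetracarboxylate | COC(=O)C(CC(C(=O)OC)C(=O)OC)C(=O)OC | starting material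
7 | tetramethyl 4,8-bis[2-(4-benzyloxy-3-methoxyphenyl)ethyl]-2,10-dioxoundecane-5,5,7,7-tetracarboxylate (bis-Michael adduct, not isolated, diastereomer mixture, no descriptor assigned) | CC(=O)CC(CCc1ccc(OCc2ccccc2)c(OC)c1)C(C(=O)OC)(C(=O)OC)CC(C(=O)OC)(C(=O)OC)C(CCc1ccc(OCc2ccccc2)c(OC)c1)CC(C)=O | intermediate
8 | dimethyl 1,1'-methylenebis{6-[2-(4-benzyloxy-3-methoxyphenyl)ethyl]-2,4-dioxocyclohexane-1-carboxylate} (diastereomer mixture, one drawn) | COC(=O)[C@]1(C[C@@]2(C(=O)OC)C(=O)CC(=O)C[C@H]2CCc2ccc(OCc3ccccc3)c(OC)c2)C(=O)CC(=O)C[C@@H]1CCc1ccc(OCc2ccccc2)c(OC)c1 | intermediate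
9 | 1,1'-methylenebis{6-[2-(4-benzyloxy-3-methoxyphenyl)ethyl]-2,4-dioxocyclohexane-1-carboxylic acid} (not isolated, diastereomer mixture, no descriptor assigned) | OC(=O)C1(CC2(C(=O)O)C(=O)CC(=O)CC2CCc2ccc(OCc3ccccc3)c(OC)c2)C(=O)CC(=O)CC1CCc1ccc(OCc2ccccc2)c(OC)c1 | intermediate
10 | 4,4'-methylenebis{5-[2-(4-benzyloxy-3-methoxyphenyl)ethyl]cyclohexane-1,3-dione} (diastereomer mixture, no descriptor assigned) | O=C1CC(=O)C(CC2C(=O)CC(=O)CC2CCc2ccc(OCc3ccccc3)c(OC)c2)C(CCc2ccc(OCc3ccccc3)c(OC)c2)C1 | intermediate
11 | 4,4'-methylenebis{5-[2-(4-benzyloxy-3-methoxyphenyl)ethyl]benzene-1,3-diol} | Oc1cc(O)c(Cc2c(O)cc(O)cc2CCc2ccc(OCc3ccccc3)c(OC)c2)c(CCc2ccc(OCc3ccccc3)c(OC)c2)c1 | intermediate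
12 | 2,2'-methylenebis{3-[2-(4-benzyloxy-3-methoxyphenyl)ethyl]-5-(triisopropylsilyloxy)phenol} | CC(C)[Si](Oc1cc(O)c(Cc2c(O)cc(O[Si](C(C)C)(C(C)C)C(C)C)cc2CCc2ccc(OCc3ccccc3)c(OC)c2)c(CCc2ccc(OCc3ccccc3)c(OC)c2)c1)(C(C)C)C(C)C | intermediate
13 | bis{2-[2-(4-benzyloxy-3-methoxyphenyl)ethyl]-6-methoxy-4-(triisopropylsilyloxy)phenyl}methane | COc1cc(O[Si](C(C)C)(C(C)C)C(C)C)cc(CCc2ccc(OCc3ccccc3)c(OC)c2)c1Cc1c(OC)cc(O[Si](C(C)C)(C(C)C)C(C)C)cc1CCc1ccc(OCc2ccccc2)c(OC)c1 | intermediate
14 | bis{2-[2-(4-benzyloxy-3-methoxyphenyl)ethyl]-4-hydroxy-6-methoxyphenyl}methane | COc1cc(CCc2cc(O)cc(OC)c2Cc2c(CCc3ccc(OCc4ccccc4)c(OC)c3)cc(O)cc2OC)ccc1OCc1ccccc1 | intermediate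
15 | bis{4-hydroxy-2-[2-(4-hydroxy-3-methoxyphenyl)ethyl]-6-methoxyphenyl}methane (CNP0079383.0) | COc1cc(CCc2cc(O)cc(OC)c2Cc2c(CCc3ccc(O)c(OC)c3)cc(O)cc2OC)ccc1O | target

## Step count and least certain steps

Total step count: 10. Longest linear sequence: 10 steps (1 to 15); 4 and 6 enter as purchased materials.

**Step 4 (key step).** The most likely failures are reversal of the congested conjugate additions and fragmentation of the anion of 6 by loss of a malonate anion. The freed malonate would then annulate on its own and give rings without the bridge. The second annulation could also stall next to the newly formed quaternary centre.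

The fallback uses known chemistry, sets out from 5 and returns at 11:
- 5 is annulated with dimethyl malonate and NaOMe in the classical one-ring Michael–Claisen manner to methyl 6-[2-(4-benzyloxy-3-methoxyphenyl)ethyl]-2,4-dioxocyclohexane-1-carboxylate F1.
- Saponification and decarboxylation give 5-[2-(4-benzyloxy-3-methoxyphenyl)ethyl]cyclohexane-1,3-dione F2.
- Dehydrogenation as in step 6 gives 5-[2-(4-benzyloxy-3-methoxyphenyl)ethyl]benzene-1,3-diol F3.
- Two molecules of F3 are joined by half an equivalent of formaldehyde under mild acid (hydroxyalkylation, then Friedel–Crafts alkylation through the quinone methide). Attack at the ring position para to one hydroxyl and ortho to the tether gives 11.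

This fallback gives up the connectivity control of the bridge. Substitution between the two hydroxyls and oligomer formation would have to be held back by an excess of F3 and by separation.

**Step 5.** Hydrolysis of the methyl esters on the quaternary C1 carbons may be slow because the acyl carbon is shielded. Forcing base could instead open a ring by retro-Claisen attack at C2. The fallback sets out from 8 and returns at 10. 8 is heated with LiCl in wet DMSO at about 150 °C (Krapcho dealkoxycarbonylation). Chloride attacks the ester methyl group in an SN2 step, so the hindered acyl carbon need not be reached, and the carboxylate loses CO2 in the same flask. This fallback makes no new compound (F0).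

**Step 6.** Dehydrogenation may stop after one ring. The electron-rich resorcinol rings formed may be iodinated, or the doubly benzylic bridge oxidized, because the product is more nucleophilic than the starting dione. The fallback sets out from 10 and returns at 11:
- 10 is converted with LiN(SiMe3)2 and Me3SiCl into 6,6'-methylenebis{5-[2-(4-benzyloxy-3-methoxyphenyl)ethyl]-1,3-bis(trimethylsilyloxy)cyclohexa-1,3-diene} F4 (one regioisomer drawn).
- F4 is dehydrogenated with Pd(OAc)2 in MeCN (Saegusa–Ito oxidation: a divalent palladium enolate forms at C5 and β-hydride elimination takes the C6 hydrogen).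
- Mild acidic work-up removes the remaining silyl groups and gives 11.

No halogen electrophile is present in this sequence.

**Step 7.** Site selection between the C2 and C4 hydroxyls may be incomplete, or a third silyl group may be taken up, because the discrimination is steric only and must succeed in both rings. The fallback sets out from 10 and returns at 15:
- 10 is condensed with benzyl alcohol (TsOH, toluene, removal of water) under equilibrating conditions. The enol ether should form at the carbonyl remote from the bridge, giving 6,6'-methylenebis{3-(benzyloxy)-5-[2-(4-benzyloxy-3-methoxyphenyl)ethyl]cyclohex-2-en-1-one} F5.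
- Dehydrogenation (catalytic I2 in DMSO) gives 2,2'-methylenebis{5-(benzyloxy)-3-[2-(4-benzyloxy-3-methoxyphenyl)ethyl]phenol} F6, in which only the C2 oxygens are free.
- Methylation (MeI, K2CO3) gives bis{4-(benzyloxy)-2-[2-(4-benzyloxy-3-methoxyphenyl)ethyl]-6-methoxyphenyl}methane F7.
- One hydrogenolysis over Pd/C removes all four benzyl groups and gives 15.

Here the oxygens are distinguished at the dione stage by the thermodynamics of enol ether formation, not by kinetic silylation of a phenol.

## Further compounds

F1 | step 4 | methyl 6-[2-(4-benzyloxy-3-methoxyphenyl)ethyl]-2,4-dioxocyclohexane-1-carboxylate | COC(=O)C1C(=O)CC(=O)CC1CCc1ccc(OCc2ccccc2)c(OC)c1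
F2 | step 4 | 5-[2-(4-benzyloxy-3-methoxyphenyl)ethyl]cyclohexane-1,3-dione | O=C1CC(=O)CC(CCc2ccc(OCc3ccccc3)c(OC)c2)C1
F3 | step 4 | 5-[2-(4-benzyloxy-3-methoxyphenyl)ethyl]benzene-1,3-diol | Oc1cc(O)cc(CCc2ccc(OCc3ccccc3)c(OC)c2)c1
F0 | step 5 | none | none
F4 | step 6 | 6,6'-methylenebis{5-[2-(4-benzyloxy-3-methoxyphenyl)ethyl]-1,3-bis(trimethylsilyloxy)cyclohexa-1,3-diene} | C[Si](C)(C)OC1=CC(O[Si](C)(C)C)=CC(CCc2ccc(OCc3ccccc3)c(OC)c2)C1CC1C(O[Si](C)(C)C)=CC(O[Si](C)(C)C)=CC1CCc1ccc(OCc2ccccc2)c(OC)c1
F5 | step 7 | 6,6'-methylenebis{3-(benzyloxy)-5-[2-(4-benzyloxy-3-methoxyphenyl)ethyl]cyclohex-2-en-1-one} | O=C1C=C(OCc2ccccc2)CC(CCc2ccc(OCc3ccccc3)c(OC)c2)C1CC1C(=O)C=C(OCc2ccccc2)CC1CCc1ccc(OCc2ccccc2)c(OC)c1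
F6 | step 7 | 2,2'-methylenebis{5-(benzyloxy)-3-[2-(4-benzyloxy-3-methoxyphenyl)ethyl]phenol} | Oc1cc(OCc2ccccc2)cc(CCc2ccc(OCc3ccccc3)c(OC)c2)c1Cc1c(O)cc(OCc2ccccc2)cc1CCc1ccc(OCc2ccccc2)c(OC)c1
F7 | step 7 | bis{4-(benzyloxy)-2-[2-(4-benzyloxy-3-methoxyphenyl)ethyl]-6-methoxyphenyl}methane | COc1cc(OCc2ccccc2)cc(CCc2ccc(OCc3ccccc3)c(OC)c2)c1Cc1c(OC)cc(OCc2ccccc2)cc1CCc1ccc(OCc2ccccc2)c(OC)c1
A1 | alternative 1 | bis{2-methoxy-6-[2-(3-methoxy-4-triisopropylsilyloxyphenyl)ethyl]phenyl}methane | COc1cccc(CCc2ccc(O[Si](C(C)C)(C(C)C)C(C)C)c(OC)c2)c1Cc1c(OC)cccc1CCc1ccc(O[Si](C(C)C)(C(C)C)C(C)C)c(OC)c1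
A2 | alternative 1 | bis{4-hydroxy-2-methoxy-6-[2-(3-methoxy-4-triisopropylsilyloxyphenyl)ethyl]phenyl}methane | COc1cc(O)cc(CCc2ccc(O[Si](C(C)C)(C(C)C)C(C)C)c(OC)c2)c1Cc1c(OC)cc(O)cc1CCc1ccc(O[Si](C(C)C)(C(C)C)C(C)C)c(OC)c1
A3 | alternative 2 | 5-(benzyloxy)-3-methoxy-2-(trimethylsilyl)phenyl trifluoromethanesulfonate | COc1cc(OCc2ccccc2)cc(OS(=O)(=O)C(F)(F)F)c1[Si](C)(C)C
A4 | alternative 2 | dimethyl 3-oxopentanedioate | COC(=O)CC(=O)CC(=O)OC
A5 | alternative 2 | bis[4-(benzyloxy)-2-methoxy-6-(2-methoxy-2-oxoethyl)phenyl] ketone | O=C(c1c(OC)cc(OCc2ccccc2)cc1CC(=O)OC)c1c(OC)cc(OCc2ccccc2)cc1CC(=O)OC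
A6 | alternative 3 | 2,2'-methylenebis{3-[2-(4-benzyloxy-3-methoxyphenyl)ethyl]cyclobut-2-en-1-one} | O=C1CC(CCc2ccc(OCc3ccccc3)c(OC)c2)=C1CC1=C(CCc2ccc(OCc3ccccc3)c(OC)c2)CC1=O
A7 | alternative 3 | methoxyacetylene | COC#C
A8 | alternative 3 | bis{2-[2-(4-benzyloxy-3-methoxyphenyl)ethyl]-4-hydroxy-6-methoxyphenyl}methane | COc1cc(CCc2cc(O)cc(OC)c2Cc2c(CCc3ccc(OCc4ccccc4)c(OC)c3)cc(O)cc2OC)ccc1OCc1ccccc1
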